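1. The vessel is closed and stirred, and its solid substrate has to dissolve before reagent can reach it. I want to know what stands in the flask after 40 min.

| flask | solid substrate | reagent | remark | time |
|---|---|---|---|---|
| summer | 0.20 M | 0.070 M | run made earlier |  |
| dusk | 0.20 M | 0.28 M | run made earlier |  |
| spring | 0.30 M | 0.14 M | run made earlier |  |
| flask | 0.20 M | 0.140 M |  | 40 min |

| run | time / min | target / % | solid product / % | solid substrate / % |
|---|---|---|---|---|
| summer | 2.00 | 0 | 0.3 | 96.4 |
| summer | 6.00 | 0 | 0 | 89.3 |
| summer | 12.0 | 2.7 | 1.7 | 80.2 |
| summer | 15.0 | 4.6 | 0 | 77.8 |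
| summer | 25.0 | 11.6 | 0.8 | 66.4 |
| summer | 30.0 | 10.4 | 0 | 64.5 |
| summer | 40.0 | 15.1 | 0.1 | 56.3 |
| dusk | 6.00 | 5.4 | 0 | 88.6 |
| dusk | 12.0 | 13.4 | 0 | 77.3 |
| dusk | 15.0 | 18.0 | 0 | 71.4 |
| dusk | 25.0 | 28.3 | 1.2 | 58.0 |
| dusk | 30.0 | 33.9 | 1.5 | 51.1 |
| dusk | 40.0 | 45.6 | 2.5 | 40.2 |
| spring | 8.00 | 3.0 | 0 | 89.7 |
| spring | 15.0 | 5.2 | 0 | 83.8 |
| spring | 25.0 | 13.9 | 0 | 76.2 |
| spring | 30.0 | 13.7 | 0.6 | 73.3 |
| spring | 40.0 | 16.1 | 3.4 | 65.3 |

(standard deviation of a reading: 1 percentage point)

- amounts and yields of target count solid product and idle adduct too
- given per volume of solution although it is solid: solid substrate, solid product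
- steps under discussion: solid substrate <-> dissolved substrate; dissolved substrate + reagent -> target; solid product <-> target; reagent + target <-> idle adduct; solid substrate -> decomposition product
- at the start none of the solid substrate is in solution
- as a choice and as an amount asked, solid substrate means what is still solid

* the species that holds most of what was charged as solid substrate, at 40 min (solid product / solid substrate / target)
* the largest share itself, whichever of these holds it, in percent of the solid substrate charged

2. I start with dissolving as the main step. Early on, summer loses 0.00357 M min⁻¹ of solid and spring loses 0.00386 M min⁻¹, although spring holds 1.50 times the charge and twice the reagent. So the loss in molarity per minute hardly moves between these two runs, and I read that as zero order in the solid. At that early pace, the flask would keep 22.8%.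

3. Next I add the slowing. Over the whole 40.0 min, spring averages 0.00260 M min⁻¹, which is slower than its early pace. I therefore define the clearing time, the charge of solid divided by this average loss. For the flask it is 76.8 min. The asked time is about half of that, so 48.0% stays solid.

4. Then I add the reagent. At equal charge, the solid left at 40 min reads 56.3% in summer and 40.2% in dusk, so reagent matters. But spring has the flask's reagent, and I change nothing. Spring's target, a reading that already counts its solid product, gives 24.1% when put on the flask's charge, less than the solid.

5. The forecast names solid substrate at 49%, noting: "Early loss is nearly the same in molar terms across the runs". My figure lies 1 percentage point below it.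

6. The flask gives solid substrate at 48.3%.

    solid substrate ⇌ dissolved substrate, rate k1*(cs1 - [dissolved substrate]) while solid is left; crystals form when [dissolved substrate] > cs1 (solubility = 0.0770 M, k = 0.0563 min⁻¹)
    dissolved substrate + reagent → target (k = 0.517 L mol⁻¹ min⁻¹)
    solid product ⇌ target, rate k3*(cs3 - [target]) while solid is left; crystals form when [target] > cs3 (solubility = 21.0 mM, k = 0.518 min⁻¹)
    reagent + target ⇌ idle adduct, settled at all times (K = 18.4 L mol⁻¹)
    solid substrate → decomposition product (k = 1.16 × 10⁻⁴ min⁻¹)

At 40.0 min, dissolved substrate is still being made 1.32 times faster than it is used up. The flask's own average loss gives a clearing time of 77.4 min. A neighbour like this flask but charged with 0.080 M of solid has a clearing time of 30.7 min at the same loss, shorter than 40 min. At 40 min its solid stands at 0%, and target holds 67.0%.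

(The numbers in the tables come from a simulation for an exercise, and the scatter is random.)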